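**Plan** (labdane numbering: ring A = C1–C5 and C10; ring B = C5–C10; C17 = CH2 on C8; C18/C19 = CH3/CO2H on C4; C20 = CH3 on C10; C11–C16 = side chain)

1. Retrosynthetic cuts, in order: the C15–O acyl bond (palmitoyl chloride); C13–C16 and C14–C15 (CH3 and CH2OH added across a C13≡C14 alkyne); C4–C18 (enolate methylation); C8=C17 (Wittig on a C8 ketone); then C5–C10 and C7–C8 together, which opens both rings to an acyclic keto-enal; last C1–C10 (Negishi coupling of two small chains).
2. Enabling feature: in ring B, C6 lies between C5 and C7, and C9 lies between C10 and C8. A ketone at C6 makes C5 and C7 nucleophilic; an enal C10=C9–C8HO makes C10 and C8 electrophilic. Because C5 and C10 are already tied by C4–C3–C2–C1, one acid-mediated Michael/aldol event closes ring A (C5–C10) and then ring B (C7–C8).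
3. Forward order: bromo keto ester 7 (C1–C7, C19) and chloro-enal 12 (C8–C14, C20) are joined at C1–C10; step 8 forms ring A, then ring B; the ring-B oxygen is moved from C6 to C8 and exchanged for CH2; C4 is methylated; the alkyne becomes the E-allylic alcohol; ester cleavage and acylation finish.
4. Stereochemistry: C4 is bought with an oxazolidinone auxiliary (step 2) and relays to the quaternary C10 in step 8. C5 and C9 are epimerisable there (C9 again at ketone 21) and should settle as in the target. C4 becomes quaternary by equatorial methylation of the ester enolate (axial CO2Me). The 13E alkene comes from syn-carboalumination.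

Key step: step 8

Remark: 12 and 14 are carried as E/Z mixtures about C9=C10, because this double bond is consumed in step 8; α/β descriptors refer to labdane numbering.

**Route**

Step 1
Reactants: 1 (S)-4-benzyl-2-oxazolidinone; 2 5-bromopentanoyl chloride
Product: 3 (S)-4-benzyl-3-(5-bromopentanoyl)oxazolidin-2-one
Conditions: n-BuLi, THF, −78 °C; then 2, −78 → 0 °C
Reagents that add atoms: none
Why: N-acylation of the lithiated oxazolidinone with an acid chloride is the standard preparation of an Evans imide, and the primary bromide is inert under these conditions.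

Step 2
Reactants: 3 (S)-4-benzyl-3-(5-bromopentanoyl)oxazolidin-2-one; 4 3-bromo-2-methylpropene
Product: 5 (S)-4-benzyl-3-[(2R)-5-bromo-2-(2-methylprop-2-enyl)pentanoyl]oxazolidin-2-one
Conditions: NaN(SiMe3)2, THF, −78 °C; then 4, −78 → −40 °C
Reagents that add atoms: none
Why: Evans alkylation: the chelated Z sodium enolate is attacked by the allylic bromide on the face away from the benzyl group, which sets C4 as R, while the unactivated primary bromide of the chain does not compete at −78 °C.

Step 3
Reactants: 5 (S)-4-benzyl-3-[(2R)-5-bromo-2-(2-methylprop-2-enyl)pentanoyl]oxazolidin-2-one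
Product: 6 methyl (2R)-5-bromo-2-(2-methylprop-2-enyl)pentanoate
Conditions: MeMgBr, MeOH, THF, 0 °C (MeOMgBr formed in the flask)
Reagents that add atoms: methanol, CO
Why: Transesterification of the imide with bromomagnesium methoxide attacks the exocyclic carbonyl selectively, frees the methyl ester without epimerising C4 and returns the auxiliary.

Step 4
Reactants: 6 methyl (2R)-5-bromo-2-(2-methylprop-2-enyl)pentanoate
Product: 7 methyl (2R)-5-bromo-2-(2-oxopropyl)pentanoate
Conditions: O3, CH2Cl2/MeOH, −78 °C; then Me2S, −78 → 25 °C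
Reagents that add atoms: ozone, [O-][O+]=O
Why: Ozonolysis with reductive work-up cleaves the only alkene, a 1,1-disubstituted one, to the methyl ketone that supplies C6 and C7.

Step 5
Reactants: 8 4-bromobut-1-yne; 9 pentane-2,4-dione
Product: 11 hept-6-yn-2-one, via 3-(but-3-ynyl)pentane-2,4-dione 10 (not isolated)
Conditions: K2CO3, EtOH, reflux
Reagents that add atoms: none
Why: C-alkylation of acetylacetone by the primary bromide, followed in the same pot by base-induced ethanolysis of one acetyl group (retro-Claisen), is a classical route to methyl ketones.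

Step 6
Reactants: 11 hept-6-yn-2-one
Product: 12 2-(but-3-ynyl)-3-chlorobut-2-enal (E/Z mixture)
Conditions: POCl3, DMF, 0 → 60 °C; then aq. NaOAc
Reagents that add atoms: N,N-dimethylformamide, CN(C)C=O; phosphoryl chloride, O=P(Cl)(Cl)Cl; water, O
Why: Vilsmeier–Haack chloroformylation of a methyl alkyl ketone goes through the more substituted enol, so the formyl group (C8) enters at the methylene carbon (C9) and chloride replaces the ketone oxygen at C10; both alkene isomers are usable because this double bond is consumed in step 8.

Step 7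
Reactants: 7 methyl (2R)-5-bromo-2-(2-oxopropyl)pentanoate; 12 2-(but-3-ynyl)-3-chlorobut-2-enal
Product: 14 methyl (2R)-7-formyl-6-methyl-2-(2-oxopropyl)undec-6-en-10-ynoate (E/Z mixture), via alkylzinc bromide 13 (not isolated)
Conditions: Zn dust, LiCl, THF, 50 °C; then 12, Pd(OAc)2 (2 mol%), SPhos (4 mol%), THF, 25 °C
Reagents that add atoms: none
Why: Negishi coupling: zinc inserts into the primary C–Br bond in the presence of LiCl without touching ester or ketone, and the β-chloro enal is an activated vinyl chloride that adds oxidatively to zerovalent palladium, so C1–C10 forms and C4 is not affected.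

Step 8
Reactants: 14 methyl (2R)-7-formyl-6-methyl-2-(2-oxopropyl)undec-6-en-10-ynoate
Product: 17 methyl 5-(but-3-ynyl)-4a-methyl-8-oxo-1,2,3,4,4a,5,8,8a-octahydronaphthalene-1-carboxylate (labdane numbering: 6-oxo-7-ene; 4α-CO2Me / 5α-H / 9β-butynyl / 10β-CH3), via keto aldehyde 15 (not isolated), via ketol 16 (not isolated)
Conditions: TsOH·H2O (0.2 equiv), toluene (0.01 M), 80 °C, Dean–Stark trap
Reagents that add atoms: none
Why: Acid catalysis converts the C6 ketone into its more substituted enol (C5=C6) and protonates the enal so that C10 becomes a tertiary, hydroxyallyl-stabilised electrophile; C5 adds to C10 (Michael addition, ring A), the aldehyde is regenerated at C8, the C7 enol of the same ketone then adds to C8 (aldol, ring B) and loss of water gives the conjugated enone. The closest known reaction type is the acid-catalysed Robinson-type annulation run in its (3+3) mode, in which both α-carbons of one ketone are joined to the β-carbon and the carbonyl carbon of an α,β-unsaturated carbonyl compound (Michael addition, then aldol condensation); here both partners sit in one chain, so two rings form. Ring A closes in a 6-(enolexo)-exo-trig Michael cyclisation and ring B in a 6-(enolendo)-exo-trig aldol cyclisation. C10 is set in the chair-like Michael transition state with the C4 ester, the enol carbon C6 and the bulky C9 arm equatorial and the C10 methyl axial, cis to the axial C4–H, so the auxiliary-derived C4 centre is relayed to the quaternary carbon; C5 (α to the C6 carbonyl) and C9 (α to the C8 carbonyl before dehydration, γ to C6 after it) can epimerise and should settle as the trans ring fusion with an equatorial side chain. The step needs constitutional selectivity, which ring size secures (C7 cannot reach C10 and C5 cannot reach C8 through six-membered transition states, and the aldehyde, having no α-hydrogen, can only be the aldol acceptor), and facial selectivity at C10, which rests on the equatorial preference of the C4 ester and of the C9 arm; high dilution suppresses intermolecular aldol reactions.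

Step 9
Reactants: 17 bicyclic 6-oxo-7-ene ester (name as in step 8)
Product: 18 7α,8α-epoxide of 17 (epoxy ketone; oxygen on the face opposite the C10 methyl)
Conditions: t-BuOOH, DBU, CH2Cl2, 0 → 25 °C
Reagents that add atoms: tert-butyl hydroperoxide, CC(C)(C)OO
Why: Nucleophilic (Weitz–Scheffer type) epoxidation of the enone: the hydroperoxide anion adds to C8 from the α-face, opposite the axial C10 methyl, and the enolate closes the epoxide; the two new centres are removed again in steps 10 and 11.

Step 10
Reactants: 18 7α,8α-epoxy-6-ketone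
Product: 19 methyl 5-(but-3-ynyl)-6-hydroxy-4a-methyl-1,2,3,4,4a,5,6,8a-octahydronaphthalene-1-carboxylate (labdane numbering: 8α-OH, 6-ene)
Conditions: N2H4·H2O, AcOH (cat.), MeOH, 0 → 25 °C, under argon
Reagents that add atoms: none
Why: Wharton transposition: the hydrazone of the α,β-epoxy ketone opens the epoxide and loses N2, which leaves the alkene at C6=C7 and the oxygen at C8 (configuration retained from the epoxide) without touching C5 or C9.

Step 11
Reactants: 19 allylic alcohol (8α-OH, 6-ene)
Product: 20 methyl 5-(but-3-ynyl)-4a-methyl-6-oxo-1,2,3,4,4a,5,6,8a-octahydronaphthalene-1-carboxylate (labdane numbering: 8-oxo-6-ene)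
Conditions: Dess–Martin periodinane, CH2Cl2, 25 °C
Reagents that add atoms: none
Why: Dess–Martin oxidation converts the secondary allylic alcohol to the enone under neutral conditions that leave alkyne and ester alone.

Step 12
Reactants: 20 8-oxo-6-ene ester
Product: 21 methyl 5-(but-3-ynyl)-4a-methyl-6-oxodecahydronaphthalene-1-carboxylate (labdane numbering: 8-oxo; 4α-CO2Me / 5α-H / 9α-H / 10β-CH3)
Conditions: K[(s-Bu)3BH], THF, −78 °C; aq. NH4Cl; then NaOMe (cat.), MeOH, 25 °C
Reagents that add atoms: none
Why: Conjugate reduction of a cyclohexenone whose β-carbon (C6) carries no substituent outside the ring by a bulky trialkylborohydride gives the saturated C8 ketone after protonation of the enolate, and methoxide equilibration places the C9 side chain equatorial (9α-H), the stable arrangement next to the quaternary C10.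

Step 13
Reactants: 21 8-oxo ester
Product: 22 methyl 5-(but-3-ynyl)-4a-methyl-6-methylidenedecahydronaphthalene-1-carboxylate (labdane numbering: 8(17)-ene; C4 still bears H)
Conditions: Ph3PCH3Br, KOt-Bu, THF, 0 °C; then 21, 0 → 65 °C
Reagents that add atoms: methyltriphenylphosphonium bromide, C[P+](c1ccccc1)(c1ccccc1)c1ccccc1.[Br-]
Why: Wittig methylenation of the hindered C8 ketone with excess ylide (part of which is consumed reversibly by the alkyne C–H) installs C17; the basic medium can only confirm the equatorial side chain at C9.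

Step 14
Reactants: 22 8(17)-ene ester
Product: 23 methyl 15,16-dinorlabd-8(17)-en-13-yn-19-oate (4α-CH3, 4β-CO2Me)
Conditions: LiN(i-Pr)2 (2.3 equiv), THF, −78 °C; then MeI (1.1 equiv), −78 → −40 °C
Reagents that add atoms: iodomethane, CI
Why: Ester enolate methylation: MeI approaches C4 from the equatorial α-face because the axial β-face is shielded by the syn-axial C10 methyl, so C18 becomes equatorial and the ester (C19) axial as in the target; the lithium acetylide formed alongside is not alkylated by MeI in THF at low temperature and is reprotonated on work-up.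

Step 15
Reactants: 23 methyl 15,16-dinorlabd-8(17)-en-13-yn-19-oate
Product: 25 methyl (13E)-15-hydroxylabda-8(17),13-dien-19-oate, via alkenylalane 24 (not isolated)
Conditions: Me3Al, Cp2ZrCl2 (0.25 equiv), CH2Cl2, 0 → 25 °C; then (CH2O)n, THF, 25 °C; aq. NH4Cl
Reagents that add atoms: trimethylaluminium, C[Al](C)C; formaldehyde (as paraformaldehyde), C=O
Why: Zirconium-catalysed carboalumination of the terminal alkyne (Negishi) adds CH3 to C13 and aluminium to C14 in a syn fashion, and the alkenylalane adds to formaldehyde with retention, which gives the 13E allylic alcohol; the 1,1-disubstituted alkene and the hindered ester should not react.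

Step 16
Reactants: 25 methyl (13E)-15-hydroxylabda-8(17),13-dien-19-oate
Product: 26 (13E)-15-hydroxylabda-8(17),13-dien-19-oic acid
Conditions: NaSEt, DMF, 100 °C; then aq. HCl to pH 3
Reagents that add atoms: none
Why: The hindered axial methyl ester resists saponification but is cleaved by SN2 attack of thiolate at the O-methyl carbon, conditions under which the alkenes and the allylic alcohol are inert.

Step 17
Reactants: 26 (13E)-15-hydroxylabda-8(17),13-dien-19-oic acid; 27 hexadecanoyl chloride
Product: 28 (13E)-15-(hexadecanoyloxy)labda-8(17),13-dien-19-oic acid (CNP0323052.1)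
Conditions: pyridine, DMAP (cat.), CH2Cl2, 0 → 25 °C; aqueous bicarbonate work-up
Reagents that add atoms: none
Why: Acylation of the primary allylic alcohol by the acid chloride; any mixed anhydride formed at the hindered tertiary carboxyl group is hydrolysed back to the acid during the bicarbonate work-up.

**Compound list**

1 | (S)-4-benzyl-2-oxazolidinone | O=C1N[C@@H](Cc2ccccc2)CO1 | starting material
2 | 5-bromopentanoyl chloride | O=C(Cl)CCCCBr | starting material
3 | (S)-4-benzyl-3-(5-bromopentanoyl)oxazolidin-2-one | O=C(CCCCBr)N1[C@@H](Cc2ccccc2)COC1=O | intermediate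
4 | 3-bromo-2-methylpropene | CC(=C)CBr | starting material
5 | (S)-4-benzyl-3-[(2R)-5-bromo-2-(2-methylprop-2-enyl)pentanoyl]oxazolidin-2-one | O=C([C@@H](CC(C)=C)CCCBr)N1[C@@H](Cc2ccccc2)COC1=O | intermediate
6 | methyl (2R)-5-bromo-2-(2-methylprop-2-enyl)pentanoate | COC(=O)[C@@H](CC(C)=C)CCCBr | intermediate
7 | methyl (2R)-5-bromo-2-(2-oxopropyl)pentanoate | COC(=O)[C@@H](CC(C)=O)CCCBr | intermediate
8 | 4-bromobut-1-yne | C#CCCBr | starting material
9 | pentane-2,4-dione | CC(=O)CC(C)=O | starting material
10 | 3-(but-3-ynyl)pentane-2,4-dione | CC(=O)C(CCC#C)C(C)=O | intermediate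
11 | hept-6-yn-2-one | CC(=O)CCCC#C | intermediate
12 | 2-(but-3-ynyl)-3-chlorobut-2-enal (E/Z mixture) | CC(Cl)=C(C=O)CCC#C | intermediate
13 | [(4R)-4-(methoxycarbonyl)-6-oxoheptyl]zinc bromide | COC(=O)[C@@H](CC(C)=O)CCC[Zn]Br | intermediate
14 | methyl (2R)-7-formyl-6-methyl-2-(2-oxopropyl)undec-6-en-10-ynoate (E/Z mixture) | COC(=O)[C@@H](CC(C)=O)CCCC(C)=C(C=O)CCC#C | intermediate
15 | methyl 2-acetyl-3-methyl-3-(1-oxohex-5-yn-2-yl)cyclohexane-1-carboxylate (4α-CO2Me / 5α-H / 10β-CH3; C9 epimers) | CC(=O)[C@@H]1[C@](C)(CCC[C@H]1C(=O)OC)C(C=O)CCC#C | intermediate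
16 | methyl 5-(but-3-ynyl)-6-hydroxy-4a-methyl-8-oxodecahydronaphthalene-1-carboxylate (labdane: 8-hydroxy-6-oxo; C8 and C9 epimers) | OC1CC(=O)[C@@H]2[C@](C)(CCC[C@H]2C(=O)OC)C1CCC#C | intermediate
17 | methyl 5-(but-3-ynyl)-4a-methyl-8-oxo-1,2,3,4,4a,5,8,8a-octahydronaphthalene-1-carboxylate (labdane: 6-oxo-7-ene; 4α-CO2Me / 5α-H / 9β-butynyl / 10β-CH3) | C1=CC(=O)[C@@H]2[C@](C)(CCC[C@H]2C(=O)OC)[C@H]1CCC#C | intermediate
18 | 7α,8α-epoxide of 17 (7α,8α-epoxy-6-ketone) | [C@H]13O[C@@H]3C(=O)[C@@H]2[C@](C)(CCC[C@H]2C(=O)OC)[C@H]1CCC#C | intermediate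
19 | methyl 5-(but-3-ynyl)-6-hydroxy-4a-methyl-1,2,3,4,4a,5,6,8a-octahydronaphthalene-1-carboxylate (labdane: 8α-OH, 6-ene) | [C@@H]1(O)C=C[C@@H]2[C@](C)(CCC[C@H]2C(=O)OC)[C@H]1CCC#C | intermediate
20 | methyl 5-(but-3-ynyl)-4a-methyl-6-oxo-1,2,3,4,4a,5,6,8a-octahydronaphthalene-1-carboxylate (labdane: 8-oxo-6-ene) | O=C1C=C[C@@H]2[C@](C)(CCC[C@H]2C(=O)OC)[C@H]1CCC#C | intermediate
21 | methyl 5-(but-3-ynyl)-4a-methyl-6-oxodecahydronaphthalene-1-carboxylate (labdane: 8-oxo; 9α-H) | O=C1CC[C@@H]2[C@](C)(CCC[C@H]2C(=O)OC)[C@H]1CCC#C | intermediate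
22 | methyl 5-(but-3-ynyl)-4a-methyl-6-methylidenedecahydronaphthalene-1-carboxylate (labdane: 8(17)-ene; 4α-CO2Me, 4β-H) | C=C1CC[C@@H]2[C@](C)(CCC[C@H]2C(=O)OC)[C@H]1CCC#C | intermediate
23 | methyl 15,16-dinorlabd-8(17)-en-13-yn-19-oate | C=C1CC[C@@H]2[C@](C)(CCC[C@]2(C)C(=O)OC)[C@H]1CCC#C | intermediate
24 | methyl (13E)-14-(dimethylalumanyl)-15-norlabda-8(17),13-dien-19-oate | C=C1CC[C@@H]2[C@](C)(CCC[C@]2(C)C(=O)OC)[C@H]1CC/C(C)=C/[Al](C)C | intermediate
25 | methyl (13E)-15-hydroxylabda-8(17),13-dien-19-oate | C=C1CC[C@@H]2[C@](C)(CCC[C@]2(C)C(=O)OC)[C@H]1CC/C(C)=C/CO | intermediate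
26 | (13E)-15-hydroxylabda-8(17),13-dien-19-oic acid | C=C1CC[C@@H]2[C@](C)(CCC[C@]2(C)C(=O)O)[C@H]1CC/C(C)=C/CO | intermediate
27 | hexadecanoyl chloride | CCCCCCCCCCCCCCCC(=O)Cl | starting material
28 | (13E)-15-(hexadecanoyloxy)labda-8(17),13-dien-19-oic acid | C=C1CC[C@@H]2[C@](C)(CCC[C@]2(C)C(=O)O)[C@H]1CC/C(C)=C/COC(=O)CCCCCCCCCCCCCCC | target

**Totals and risks**

Total step count: 17. Longest linear sequence: 15 steps (steps 1–4 and 7–17); the two-step branch (steps 5 and 6) joins at step 7.

Steps most likely to fail:

Step 8. The Michael addition onto the fully substituted C10 may be slower than acid-promoted self-condensation of the aldehyde or a vinylogous aldol attack of the enal dienol (through C1) on the C6 ketone, and facial discrimination at C10 may be incomplete. The fallback replaces the thermodynamic acid cascade by a preformed nucleophile and two separate ring closures. It sets out from 7: TMSCl, NaI and Et3N in MeCN should give the more substituted silyl enol ether with bromide–iodide exchange, methyl (2R)-5-iodo-2-[2-(trimethylsilyloxy)prop-1-enyl]pentanoate F1. Zinc insertion (Zn, LiCl, THF) and Negishi coupling with 12 (Pd(OAc)2, SPhos) should give methyl (2R)-7-formyl-6-methyl-2-[2-(trimethylsilyloxy)prop-1-enyl]undec-6-en-10-ynoate F2. TiCl4 in CH2Cl2 at −78 °C should then close ring A by an intramolecular Mukaiyama–Michael addition (a compact, low-temperature transition state) to give keto aldehyde 15, now isolated. Piperidine and AcOH in refluxing benzene should close ring B by aldol condensation, and the fallback comes back to the route at 17.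

Step 10. Hydrazone formation at the hindered C6 carbonyl may lag behind hydrazinolysis of the methyl ester or base-induced opening of the epoxide. The fallback moves the oxygen by an allylic alcohol transposition instead and sets out from 17: Luche reduction (NaBH4, CeCl3·7H2O, MeOH, hydride from the α-face) should give methyl 5-(but-3-ynyl)-8-hydroxy-4a-methyl-1,2,3,4,4a,5,8,8a-octahydronaphthalene-1-carboxylate (6β-OH, 7-ene) F3. Catalytic Ph3SiOReO3 in Et2O at 0 °C should equilibrate it suprafacially to the less congested 8β-hydroxy epimer of 19 F4, the 6β-hydroxyl being syn-axial to the C10 methyl. Dess–Martin oxidation of F4 comes back to the route at 20.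

Step 15. Me3Al may attack the ester, carbometalation may stall, or the alkenylalane may add sluggishly to paraformaldehyde. The fallback builds the trisubstituted alkene by olefination and sets out from 23: alkyne hydration (Ph3PAuCl and AgOTf, cat., aqueous dioxane, 60 °C) should give methyl 13-oxo-14,15-dinorlabd-8(17)-en-19-oate F5. Horner–Wadsworth–Emmons reaction with (EtO)2P(O)CH2CO2Et and NaH in THF should give, after removal of the minor Z isomer, 15-ethyl 19-methyl (13E)-labda-8(17),13-diene-15,19-dioate F6. i-Bu2AlH (2.2 equiv) in CH2Cl2 at −78 °C should reduce only the unhindered conjugated ester, and the fallback comes back to the route at 25.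

**Further compounds**

F1 | step 8 | methyl (2R)-5-iodo-2-[2-(trimethylsilyloxy)prop-1-enyl]pentanoate | COC(=O)[C@@H](C=C(C)O[Si](C)(C)C)CCCI
F2 | step 8 | methyl (2R)-7-formyl-6-methyl-2-[2-(trimethylsilyloxy)prop-1-enyl]undec-6-en-10-ynoate | COC(=O)[C@@H](C=C(C)O[Si](C)(C)C)CCCC(C)=C(C=O)CCC#C
F3 | step 10 | methyl 5-(but-3-ynyl)-8-hydroxy-4a-methyl-1,2,3,4,4a,5,8,8a-octahydronaphthalene-1-carboxylate (6β-OH, 7-ene) | C1=C[C@@H](O)[C@@H]2[C@](C)(CCC[C@H]2C(=O)OC)[C@H]1CCC#C
F4 | step 10 | 8β-hydroxy epimer of 19 | [C@H]1(O)C=C[C@@H]2[C@](C)(CCC[C@H]2C(=O)OC)[C@H]1CCC#C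
F5 | step 15 | methyl 13-oxo-14,15-dinorlabd-8(17)-en-19-oate | C=C1CC[C@@H]2[C@](C)(CCC[C@]2(C)C(=O)OC)[C@H]1CCC(C)=O
F6 | step 15 | 15-ethyl 19-methyl (13E)-labda-8(17),13-diene-15,19-dioate | C=C1CC[C@@H]2[C@](C)(CCC[C@]2(C)C(=O)OC)[C@H]1CC/C(C)=C/C(=O)OCC
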